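**Retrosynthetic overview**
1. Target 16 ⇐ its 4'-O-benzyl ether 15 (hydrogenolysis last).
2. The pyranone C ring of 15, the only ring made in the route, ⇐ 2'-hydroxychalcone 13 by oxidative cyclisation.
3. Chalcone 13 ⇐ Claisen–Schmidt aldol condensation of acetophenone 9 with aldehyde 11 (key C–C bond, Cα–Cβ).
4. A-ring ketone 9 ⇐ 2,3,4,5-tetramethoxyphenol 8 ⇐ 1,2,3,4-tetramethoxybenzene 4 ⇐ 2,3,4-trimethoxybenzaldehyde 1 (CHO→OH, methylation, formylation, CHO→OH, C-acetylation).
5. B-ring aldehyde 11 ⇐ syringaldehyde 10 (benzylation); both benzene rings are bought.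

**Assumptions:** The target has no stereocentre, so "single enantiomer" needs no stereocontrol. The only stereo-elements on the way are the E-alkene of 13 and the racemic, transient centres of 12 and 14, which are destroyed. Promoting acids and bases (cat. H2SO4, BF3·OEt2, KOH in step 7), cat. I2 and Pd/C are treated as standing outside the balanced equation of their step.

**Step 1**
Reactants: 1 2,3,4-trimethoxybenzaldehyde
Product: 3 2,3,4-trimethoxyphenol, via 2,3,4-trimethoxyphenyl formate 2 (not isolated)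
Conditions: 30% aq. H2O2 (1.3 eq), cat. H2SO4, MeOH, rt
Reagents that add atoms: hydrogen peroxide, OO
Why: Acid-catalysed Dakin-type Baeyer–Villiger oxidation, in which the o,p-methoxylated aryl group migrates to give formate 2, which is methanolysed in situ to the phenol.

**Step 2**
Reactants: 3 2,3,4-trimethoxyphenol
Product: 4 1,2,3,4-tetramethoxybenzene
Conditions: MeI (1.5 eq), K2CO3, acetone, reflux
Reagents that add atoms: iodomethane, CI
Why: Williamson O-methylation (SN2) of the only nucleophilic site, the phenoxide.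

**Step 3**
Reactants: 4 1,2,3,4-tetramethoxybenzene
Product: 6 2,3,4,5-tetramethoxybenzaldehyde, via aryl iminium dichlorophosphate 5 (not isolated)
Conditions: POCl3 (1.5 eq), DMF, 0 → 80 °C; then H2O, 0 → 60 °C
Reagents that add atoms: N,N-dimethylformamide, CN(C)C=O; water, O
Why: Vilsmeier–Haack formylation at one of the two equivalent free positions (para to one OMe, ortho to another), followed by hydrolysis of iminium 5.

**Step 4**
Reactants: 6 2,3,4,5-tetramethoxybenzaldehyde
Product: 8 2,3,4,5-tetramethoxyphenol, via 2,3,4,5-tetramethoxyphenyl formate 7 (not isolated)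
Conditions: 30% aq. H2O2 (1.2 eq), cat. H2SO4, MeOH, rt; use 8 promptly
Reagents that add atoms: hydrogen peroxide, OO
Why: Dakin-type Baeyer–Villiger oxidation again favoured by the ortho- and para-methoxy groups, with in situ methanolysis of formate 7.

**Step 5**
Reactants: 8 2,3,4,5-tetramethoxyphenol
Product: 9 2'-hydroxy-3',4',5',6'-tetramethoxyacetophenone [1-(2-hydroxy-3,4,5,6-tetramethoxyphenyl)ethan-1-one]
Conditions: AcOH, BF3·OEt2 (3 eq), 85 °C; then H2O
Reagents that add atoms: acetic acid, CC(=O)O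
Why: BF3-mediated Friedel–Crafts C-acylation (Nencki/Fries type) at the only unsubstituted ring carbon, which is ortho to OH and para to an OMe, giving the chelation-stabilised o-hydroxy ketone.

**Step 6**
Reactants: 10 syringaldehyde (4-hydroxy-3,5-dimethoxybenzaldehyde)
Product: 11 4-(benzyloxy)-3,5-dimethoxybenzaldehyde
Conditions: BnBr (1.2 eq), K2CO3, DMF, 60 °C
Reagents that add atoms: benzyl bromide, BrCc1ccccc1
Why: Williamson benzylation masks the phenol, whose phenoxide would otherwise deactivate the aldehyde towards enolate addition.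

**Step 7**
Reactants: 9 2'-hydroxy-3',4',5',6'-tetramethoxyacetophenone; 11 4-(benzyloxy)-3,5-dimethoxybenzaldehyde (1.1 eq)
Product: 13 (2E)-3-[4-(benzyloxy)-3,5-dimethoxyphenyl]-1-(2-hydroxy-3,4,5,6-tetramethoxyphenyl)prop-2-en-1-one, via racemic β-hydroxy ketone aldol adduct 12 (not isolated)
Conditions: 50% aq. KOH, EtOH, rt, 48 h; then 1 M HCl to pH 4
Reagents that add atoms: none
Why: Claisen–Schmidt crossed aldol condensation in which the methyl-ketone enolate of 9 adds to the non-enolisable aldehyde 11 and E1cB dehydration of 12 gives the thermodynamically favoured E-enone.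

**Step 8**
Reactants: 13 the (E)-2'-hydroxychalcone
Product: 15 4'-(benzyloxy)-3',5,5',6,7,8-hexamethoxyflavone, via racemic flavanone 14 (not isolated)
Conditions: I2 (10 mol %), DMSO, 120 °C
Reagents that add atoms: none
Why: Iodine-catalysed oxidative cyclisation in which oxa-Michael closure of the 2'-OH gives flavanone 14, which iodine dehydrogenates with DMSO as terminal oxidant, leaving the benzyl and methyl ethers intact.

**Step 9**
Reactants: 15 4'-(benzyloxy)-3',5,5',6,7,8-hexamethoxyflavone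
Product: 16 4'-hydroxy-3',5,5',6,7,8-hexamethoxyflavone
Conditions: H2 (1 atm), 10% Pd/C, EtOAc–MeOH, rt; stop when 15 is consumed
Reagents that add atoms: none
Why: Catalytic hydrogenolysis of the benzylic C–O bond, to which the chromone C2=C3 bond, the carbonyl and the aryl methyl ethers are inert at 1 atm and room temperature.

**Compound list**
1 | 2,3,4-trimethoxybenzaldehyde | COc1ccc(C=O)c(OC)c1OC | starting material
2 | 2,3,4-trimethoxyphenyl formate | COc1ccc(OC=O)c(OC)c1OC | intermediate (not isolated)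
3 | 2,3,4-trimethoxyphenol | COc1ccc(O)c(OC)c1OC | intermediate
4 | 1,2,3,4-tetramethoxybenzene | COc1ccc(OC)c(OC)c1OC | intermediate
5 | N,N-dimethyl-(2,3,4,5-tetramethoxyphenyl)methaniminium dichlorophosphate | COc1cc(C=[N+](C)C)c(OC)c(OC)c1OC.[O-]P(=O)(Cl)Cl | intermediate (not isolated)
6 | 2,3,4,5-tetramethoxybenzaldehyde | COc1cc(C=O)c(OC)c(OC)c1OC | intermediate
7 | 2,3,4,5-tetramethoxyphenyl formate | COc1cc(OC=O)c(OC)c(OC)c1OC | intermediate (not isolated)
8 | 2,3,4,5-tetramethoxyphenol | COc1cc(O)c(OC)c(OC)c1OC | intermediate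
9 | 1-(2-hydroxy-3,4,5,6-tetramethoxyphenyl)ethan-1-one | CC(=O)c1c(O)c(OC)c(OC)c(OC)c1OC | intermediate
10 | syringaldehyde (4-hydroxy-3,5-dimethoxybenzaldehyde) | COc1cc(C=O)cc(OC)c1O | starting material
11 | 4-(benzyloxy)-3,5-dimethoxybenzaldehyde | COc1cc(C=O)cc(OC)c1OCc1ccccc1 | intermediate
12 | 3-[4-(benzyloxy)-3,5-dimethoxyphenyl]-3-hydroxy-1-(2-hydroxy-3,4,5,6-tetramethoxyphenyl)propan-1-one (racemic) | COc1cc(C(O)CC(=O)c2c(O)c(OC)c(OC)c(OC)c2OC)cc(OC)c1OCc1ccccc1 | intermediate (not isolated)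
13 | (2E)-3-[4-(benzyloxy)-3,5-dimethoxyphenyl]-1-(2-hydroxy-3,4,5,6-tetramethoxyphenyl)prop-2-en-1-one | COc1cc(/C=C/C(=O)c2c(O)c(OC)c(OC)c(OC)c2OC)cc(OC)c1OCc1ccccc1 | intermediate
14 | 2-[4-(benzyloxy)-3,5-dimethoxyphenyl]-5,6,7,8-tetramethoxychroman-4-one (racemic) | COc1cc(C2CC(=O)c3c(OC)c(OC)c(OC)c(OC)c3O2)cc(OC)c1OCc1ccccc1 | intermediate (not isolated)
15 | 4'-(benzyloxy)-3',5,5',6,7,8-hexamethoxyflavone | COc1cc(-c2cc(=O)c3c(OC)c(OC)c(OC)c(OC)c3o2)cc(OC)c1OCc1ccccc1 | intermediate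
16 | 4'-hydroxy-3',5,5',6,7,8-hexamethoxyflavone (achiral) | COc1cc(-c2cc(=O)c3c(OC)c(OC)c(OC)c(OC)c3o2)cc(OC)c1O | target

**Totals**
Total step count: 9. Longest linear sequence: 8 steps (steps 1, 2, 3, 4, 5, 7, 8, 9); the B-ring branch is step 6.

**Three steps most likely to fail, with fallbacks**

Step 5 (C-acetylation of the pentaoxygenated ring). The reaction may stop at the O-acetate or lose the methyl ether next to the new carbonyl. The fallback sets out from phenol 8 and installs the acetyl group by directed ortho-metalation. MOMCl/i-Pr2NEt (CH2Cl2, 0 °C → rt) gives 1-(methoxymethoxy)-2,3,4,5-tetramethoxybenzene F1. n-BuLi (THF, 0 °C) removes the only ring proton, flanked by OMOM and OMe, to give [2-(methoxymethoxy)-3,4,5,6-tetramethoxyphenyl]lithium F2. N-Methoxy-N-methylacetamide (−78 °C) gives the stable tetrahedral adduct lithium 1-[methoxy(methyl)amino]-1-[2-(methoxymethoxy)-3,4,5,6-tetramethoxyphenyl]ethan-1-olate F3. Quenching with 1 M HCl collapses it to 1-[2-(methoxymethoxy)-3,4,5,6-tetramethoxyphenyl]ethan-1-one F4. HCl/MeOH (rt to 40 °C) then removes the MOM group, and the route is rejoined at acetophenone 9.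

Step 8 (oxidative cyclisation). HI formed at 120 °C may cleave the benzyl or 5-methyl ether, or flavanone may remain. The fallback builds the pyranone by Baker–Venkataraman chemistry, setting out from aldehyde 11 and using ketone 9. Pinnick oxidation of 11 (NaClO2, NaH2PO4, 2-methyl-2-butene, t-BuOH/H2O) gives 4-(benzyloxy)-3,5-dimethoxybenzoic acid F5. EDC·HCl/DMAP (CH2Cl2, rt) esterifies the phenol of 9 to 2-acetyl-3,4,5,6-tetramethoxyphenyl 4-(benzyloxy)-3,5-dimethoxybenzoate F6. KOH/pyridine (50 °C) effects O→C acyl transfer to 1-[4-(benzyloxy)-3,5-dimethoxyphenyl]-3-(2-hydroxy-3,4,5,6-tetramethoxyphenyl)propane-1,3-dione F7. Cyclodehydration (cat. H2SO4, AcOH, 60 °C) rejoins the route at flavone 15.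

Step 9 (hydrogenolysis). The chromone C2=C3 bond may be over-reduced, or cleavage of the doubly ortho-flanked benzyl ether may be slow. The fallback changes the protecting group to one removed by mild acid and sets out from syringaldehyde 10. MOMCl/i-Pr2NEt (CH2Cl2) gives 3,5-dimethoxy-4-(methoxymethoxy)benzaldehyde F8. Claisen–Schmidt condensation with 9 (KOH, EtOH, rt) passes through the aldol 3-[3,5-dimethoxy-4-(methoxymethoxy)phenyl]-3-hydroxy-1-(2-hydroxy-3,4,5,6-tetramethoxyphenyl)propan-1-one F9, which is not isolated. It gives (2E)-3-[3,5-dimethoxy-4-(methoxymethoxy)phenyl]-1-(2-hydroxy-3,4,5,6-tetramethoxyphenyl)prop-2-en-1-one F10. I2 (cat.)/DMSO at 120 °C converts this through the flavanone 2-[3,5-dimethoxy-4-(methoxymethoxy)phenyl]-5,6,7,8-tetramethoxychroman-4-one F11, not isolated, into 3',5,5',6,7,8-hexamethoxy-4'-(methoxymethoxy)flavone F12. HCl (2 M)/MeOH–THF at 40 °C removes the MOM group and reaches target 16 without any reduction step; MOM lost already in the iodine step simply gives 16 directly.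

**Further compounds**
F1 | step 5 | 1-(methoxymethoxy)-2,3,4,5-tetramethoxybenzene | COCOc1cc(OC)c(OC)c(OC)c1OC
F2 | step 5 | [2-(methoxymethoxy)-3,4,5,6-tetramethoxyphenyl]lithium | [Li]c1c(OCOC)c(OC)c(OC)c(OC)c1OC
F3 | step 5 | lithium 1-[methoxy(methyl)amino]-1-[2-(methoxymethoxy)-3,4,5,6-tetramethoxyphenyl]ethan-1-olate (racemic) | [Li+].[O-]C(C)(N(C)OC)c1c(OCOC)c(OC)c(OC)c(OC)c1OC
F4 | step 5 | 1-[2-(methoxymethoxy)-3,4,5,6-tetramethoxyphenyl]ethan-1-one | CC(=O)c1c(OCOC)c(OC)c(OC)c(OC)c1OC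
F5 | step 8 | 4-(benzyloxy)-3,5-dimethoxybenzoic acid | COc1cc(C(=O)O)cc(OC)c1OCc1ccccc1
F6 | step 8 | 2-acetyl-3,4,5,6-tetramethoxyphenyl 4-(benzyloxy)-3,5-dimethoxybenzoate | CC(=O)c1c(OC(=O)c2cc(OC)c(OCc3ccccc3)c(OC)c2)c(OC)c(OC)c(OC)c1OC
F7 | step 8 | 1-[4-(benzyloxy)-3,5-dimethoxyphenyl]-3-(2-hydroxy-3,4,5,6-tetramethoxyphenyl)propane-1,3-dione | COc1cc(C(=O)CC(=O)c2c(O)c(OC)c(OC)c(OC)c2OC)cc(OC)c1OCc1ccccc1
F8 | step 9 | 3,5-dimethoxy-4-(methoxymethoxy)benzaldehyde | COCOc1c(OC)cc(C=O)cc1OC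
F9 | step 9 | 3-[3,5-dimethoxy-4-(methoxymethoxy)phenyl]-3-hydroxy-1-(2-hydroxy-3,4,5,6-tetramethoxyphenyl)propan-1-one (racemic) | COCOc1c(OC)cc(C(O)CC(=O)c2c(O)c(OC)c(OC)c(OC)c2OC)cc1OC
F10 | step 9 | (2E)-3-[3,5-dimethoxy-4-(methoxymethoxy)phenyl]-1-(2-hydroxy-3,4,5,6-tetramethoxyphenyl)prop-2-en-1-one | COCOc1c(OC)cc(/C=C/C(=O)c2c(O)c(OC)c(OC)c(OC)c2OC)cc1OC
F11 | step 9 | 2-[3,5-dimethoxy-4-(methoxymethoxy)phenyl]-5,6,7,8-tetramethoxychroman-4-one (racemic) | COCOc1c(OC)cc(C2CC(=O)c3c(OC)c(OC)c(OC)c(OC)c3O2)cc1OC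
F12 | step 9 | 3',5,5',6,7,8-hexamethoxy-4'-(methoxymethoxy)flavone | COCOc1c(OC)cc(-c2cc(=O)c3c(OC)c(OC)c(OC)c(OC)c3o2)cc1OC
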